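Numbering follows the tetralin core: C1 is the diarylmethine, C2/C3 carry the CH2OH carbons C9/C9′, C4 is the benzylic CH2, and C4a–C8a form ring A. C1 can support a cation (trimethoxyphenyl donor) and C3 an enolate once C9′ is a lactone carbonyl. The target is therefore traced back to a cyclopropane C1–C2–C3 whose C1–C3 bond is polarised and expendable. One flask converts an achiral, open-chain (E)-cinnamyl 2-diazo-3-arylpropanoate into the lactone-fused tetralin. A chiral dirhodium carbene closes cyclopropane plus lactone, then a Lewis acid cleaves C1–C3 and C8a attacks C1 to close ring B. Bromine on C5 keeps the other ortho site shut. Hydride reduction and hydrogenolysis finish.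

Key step: step 10

Design notes
- **Ring A regiochemistry:** electrophilic bromination of 5-hydroxyvanillin is avoided. A free 3-hydroxyl next to an alkoxy group sends bromine to its own ortho position (isovanillin gives 2-bromoisovanillin). That position is also para to the methoxy group, so the halogen would land on the carbon that must become C8a. The order is therefore inverted: bromine is placed ortho to a free phenol standing where the C6 methoxy group belongs, and the phenol is methylated afterwards. The substitution pattern of the key-step precursor stays the same.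
- **Assumption:** the alpha-benzyl diazo ester follows the facial preference of allylic diazoacetates and diazopropionates, where (S)-configured carboxamidate ligands lead to the (1R,5S)-3-oxabicyclo[3.1.0]hexan-2-one series, so the (1S,5R) series needed for (2R) calls for the (4R)-ligand (the (4S)-catalyst would be used if the sense proved reversed).
- **Last step:** NaOAc is the HBr scavenger, because an amine base can slow O-debenzylation over Pd/C and promotes autoxidation of the free catechol.
- **Ligand:** MPPIM = methyl 1-(3-phenylpropanoyl)-2-oxoimidazolidine-4-carboxylate.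

Step 1
Reactants: 1 methyl gallate (methyl 3,4,5-trihydroxybenzoate)
Product: 2 methyl 3,4-bis(benzyloxy)-5-hydroxybenzoate
Conditions: BnBr (2.05 equiv), K2CO3 (2.1 equiv), DMF, 0 °C to rt; chromatography
Reagents that add atoms: benzyl bromide, BrCc1ccccc1
Why: Williamson etherification under stoichiometric control, in which the 4-OH (acidified by the para ester) is alkylated first and one of the two equivalent flanking phenols second, so the 3,4-dibenzyl ether should dominate and the mono- and tribenzyl ethers are removed on silica.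

Step 2
Reactants: 2 methyl 3,4-bis(benzyloxy)-5-hydroxybenzoate
Product: 3 methyl 4,5-bis(benzyloxy)-2-bromo-3-hydroxybenzoate
Conditions: DBDMH (0.52 equiv), CHCl3, rt, dark
Reagents that add atoms: 1,3-dibromo-5,5-dimethylhydantoin (DBDMH), CC1(C)N(Br)C(=O)N(Br)C1=O
Why: Ortho-monobromination of a phenol by an N-bromo imide in a non-polar solvent, where the only free ortho carbon (also para to a benzyloxy group and flanked by the small OH) should react ahead of the para carbon, which is squeezed between ester and benzyloxy group.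

Step 3
Reactants: 3 methyl 4,5-bis(benzyloxy)-2-bromo-3-hydroxybenzoate
Product: 4 methyl 4,5-bis(benzyloxy)-2-bromo-3-methoxybenzoate
Conditions: MeI (1.5 equiv), K2CO3, DMF, rt
Reagents that add atoms: iodomethane, CI
Why: Williamson O-methylation of the only acidic site with a small electrophile fixes the future C6 methoxy group next to the blocking bromine.

Step 4
Reactants: 4 methyl 4,5-bis(benzyloxy)-2-bromo-3-methoxybenzoate
Product: 5 [4,5-bis(benzyloxy)-2-bromo-3-methoxyphenyl]methanol
Conditions: i-Bu2AlH (2.5 equiv), CH2Cl2, −78 to 0 °C; aq. potassium sodium tartrate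
Reagents that add atoms: none
Why: Ester-to-alcohol reduction with i-Bu2AlH, which at low temperature leaves the aryl bromide and the benzyl ethers untouched.

Step 5
Reactants: 5 [4,5-bis(benzyloxy)-2-bromo-3-methoxyphenyl]methanol
Product: 6 1,2-bis(benzyloxy)-4-bromo-5-(bromomethyl)-3-methoxybenzene
Conditions: PBr3 (0.4 equiv), CH2Cl2, 0 °C; used without storage
Reagents that add atoms: phosphorus tribromide, BrP(Br)Br
Why: Benzylic alcohol to bromide through the phosphite ester and SN2 displacement by bromide, the ortho bromine tempering the ionisation tendency of this electron-rich benzylic halide.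

Step 6
Reactants: 7 methyl (E)-3,4,5-trimethoxycinnamate
Product: 8 (E)-3-(3,4,5-trimethoxyphenyl)prop-2-en-1-ol
Conditions: i-Bu2AlH (2.3 equiv), CH2Cl2, −78 to 0 °C; aq. potassium sodium tartrate
Reagents that add atoms: none
Why: 1,2-Reduction of an unsaturated ester by i-Bu2AlH gives the allylic alcohol with the E-alkene intact and avoids the conjugate reduction that LiAlH4 can cause on cinnamates.

Step 7
Reactants: 8 (E)-3-(3,4,5-trimethoxyphenyl)prop-2-en-1-ol; 9 2,2,6-trimethyl-4H-1,3-dioxin-4-one
Product: 10 (E)-3-(3,4,5-trimethoxyphenyl)allyl 3-oxobutanoate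
Conditions: toluene, reflux, acetone distilled off
Reagents that add atoms: none
Why: Thermal retro-hetero-Diels–Alder cleavage of the dioxinone releases acetylketene, which the alcohol traps as its acetoacetate under neutral conditions at a temperature below the onset of Carroll rearrangement.

Step 8
Reactants: 10 (E)-3-(3,4,5-trimethoxyphenyl)allyl 3-oxobutanoate; 6 1,2-bis(benzyloxy)-4-bromo-5-(bromomethyl)-3-methoxybenzene
Product: 11 (E)-3-(3,4,5-trimethoxyphenyl)allyl 2-[4,5-bis(benzyloxy)-2-bromo-3-methoxybenzyl]-3-oxobutanoate (racemic)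
Conditions: 10 (1.15 equiv), NaH (1.0 equiv), THF, 0 °C; then 6, rt
Reagents that add atoms: none
Why: Acetoacetic ester alkylation (SN2 of a stabilised enolate on a benzylic bromide), with a slight excess of enolate limiting double alkylation and a new stereocentre that is racemic and is erased in the next step.

Step 9
Reactants: 11 (E)-3-(3,4,5-trimethoxyphenyl)allyl 2-[4,5-bis(benzyloxy)-2-bromo-3-methoxybenzyl]-3-oxobutanoate
Product: 12 (E)-3-(3,4,5-trimethoxyphenyl)allyl 3-[4,5-bis(benzyloxy)-2-bromo-3-methoxyphenyl]-2-diazopropanoate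
Conditions: p-ABSA (1.3 equiv), DBU (1.5 equiv), MeCN, 0 °C to rt; quick filtration through silica, used promptly
Reagents that add atoms: 4-acetamidobenzenesulfonyl azide (p-ABSA), CC(=O)Nc1ccc(cc1)S(=O)(=O)N=[N+]=[N-]
Why: Deacylative Regitz diazo transfer, in which the enolate attacks the terminal azide nitrogen and the adduct collapses with migration of the acetyl group to the sulfonamide nitrogen, a standard entry to alpha-alkyl diazo esters from 2-alkylacetoacetates.

Step 10
Reactants: 12 (E)-3-(3,4,5-trimethoxyphenyl)allyl 3-[4,5-bis(benzyloxy)-2-bromo-3-methoxyphenyl]-2-diazopropanoate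
Product: 14 (3aR,4S,9aS)-5,6-bis(benzyloxy)-8-bromo-7-methoxy-4-(3,4,5-trimethoxyphenyl)-3a,4,9,9a-tetrahydronaphtho[2,3-c]furan-1(3H)-one, via cyclopropane-fused lactone 13 (not isolated)
Conditions: Rh2(4R-MPPIM)4 (1 mol %), CH2Cl2, reflux, 12 added by syringe pump over 10 h; then Sc(OSO2CF3)3 (20 mol %), same flask, rt to reflux
Reagents that add atoms: none
Why: The divalent-rhodium carboxamidate expels N2 from 12 and the carbene at C3 adds in a concerted, stereospecific [2+1] fashion to the tethered E-alkene, so that C2–C3 and C1–C3 form together and the ester tether is thereby closed to the five-membered lactone of 13 (closest known type: enantioselective intramolecular cyclopropanation of allylic diazoacetates and diazopropionates, here stretched to an alpha-benzyl member). Sc(OSO2CF3)3 on the lactone carbonyl then heterolyses the donor–acceptor bond C1–C3 to a trimethoxybenzyl cation and a scandium enolate, and C8a attacks C1 in an intramolecular Friedel–Crafts alkylation that closes the six-membered ring B along the chain C1–C2–C3–C4–C4a, as in the Lewis acid cyclisation of 2-arylcyclopropyl carbonyl compounds to 1-aryltetralins. C2 is fixed by the catalyst, which selects the alkene face, and none of its bonds is broken afterwards. C1 is planar in the cation and is re-set in the ring closure with the aryl group anti to C9, the arrangement that avoids the lactone CH2 and lets the aryl group turn away from the C8 benzyloxy group (the same 1,2-trans outcome as in acid cyclisations of 7-hydroxydibenzylbutyrolactones), while C3 is set by C-protonation of the enolate with the arenium proton to give the cis ring fusion, which is also the thermodynamic isomer at this enolisable centre. The step needs attack at C8a only, and this is secured structurally because C5 carries bromine while C8a is para to the C6 methoxy and ortho to the C8 benzyloxy group. It also needs cyclopropanation to beat 1,2-hydride shift from C4 and ring closure to beat proton loss from the cation: the weakly electrophilic carboxamidate carbene, the short tether, the electron-withdrawing ortho bromine and slow addition serve the first, and the reversibility of proton loss under the acidic conditions serves the second.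

Step 11
Reactants: 14 (3aR,4S,9aS)-5,6-bis(benzyloxy)-8-bromo-7-methoxy-4-(3,4,5-trimethoxyphenyl)-3a,4,9,9a-tetrahydronaphtho[2,3-c]furan-1(3H)-one
Product: 15 [(1S,2R,3S)-7,8-bis(benzyloxy)-5-bromo-6-methoxy-1-(3,4,5-trimethoxyphenyl)-1,2,3,4-tetrahydronaphthalene-2,3-diyl]dimethanol
Conditions: LiAlH4 (2 equiv), THF, 0 °C; aq. NaOH work-up
Reagents that add atoms: none
Why: Hydride reduction of a gamma-lactone to the 1,4-diol, in which carbonyl addition is faster than enolisation and C3 already holds the favoured cis relation, so no stereocentre should move (partial loss of bromine would be harmless).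

Step 12
Reactants: 15 [(1S,2R,3S)-7,8-bis(benzyloxy)-5-bromo-6-methoxy-1-(3,4,5-trimethoxyphenyl)-1,2,3,4-tetrahydronaphthalene-2,3-diyl]dimethanol
Product: 16 (6S,7R,8S)-6,7-bis(hydroxymethyl)-3-methoxy-8-(3,4,5-trimethoxyphenyl)-5,6,7,8-tetrahydronaphthalene-1,2-diol (target; tetralin numbering 1S,2R,3S)
Conditions: H2 (1 atm), 10% Pd/C, NaOAc (1.5 equiv), MeOH–EtOAc, rt; filtration and concentration under argon
Reagents that add atoms: none
Why: Heterogeneous hydrogenolysis cleaves both aryl benzyl ethers and the aryl C–Br bond in one operation while NaOAc takes up HBr, and the sp3 stereocentres and the C1–aryl bonds are inert to these conditions.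

Compound list
1 | methyl gallate | COC(=O)c1cc(O)c(O)c(O)c1 | starting material
2 | methyl 3,4-bis(benzyloxy)-5-hydroxybenzoate | COC(=O)c1cc(O)c(OCc2ccccc2)c(OCc2ccccc2)c1 | intermediate
3 | methyl 4,5-bis(benzyloxy)-2-bromo-3-hydroxybenzoate | COC(=O)c1cc(OCc2ccccc2)c(OCc2ccccc2)c(O)c1Br | intermediate
4 | methyl 4,5-bis(benzyloxy)-2-bromo-3-methoxybenzoate | COC(=O)c1cc(OCc2ccccc2)c(OCc2ccccc2)c(OC)c1Br | intermediate
5 | [4,5-bis(benzyloxy)-2-bromo-3-methoxyphenyl]methanol | OCc1cc(OCc2ccccc2)c(OCc2ccccc2)c(OC)c1Br | intermediate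
6 | 1,2-bis(benzyloxy)-4-bromo-5-(bromomethyl)-3-methoxybenzene | BrCc1cc(OCc2ccccc2)c(OCc2ccccc2)c(OC)c1Br | intermediate
7 | methyl (E)-3,4,5-trimethoxycinnamate | COC(=O)/C=C/c1cc(OC)c(OC)c(OC)c1 | starting material
8 | (E)-3-(3,4,5-trimethoxyphenyl)prop-2-en-1-ol | OC/C=C/c1cc(OC)c(OC)c(OC)c1 | intermediate
9 | 2,2,6-trimethyl-4H-1,3-dioxin-4-one | CC1=CC(=O)OC(C)(C)O1 | starting material
10 | (E)-3-(3,4,5-trimethoxyphenyl)allyl 3-oxobutanoate | CC(=O)CC(=O)OC/C=C/c1cc(OC)c(OC)c(OC)c1 | intermediate
11 | (E)-3-(3,4,5-trimethoxyphenyl)allyl 2-[4,5-bis(benzyloxy)-2-bromo-3-methoxybenzyl]-3-oxobutanoate, racemic at the alpha carbon | CC(=O)C(Cc1cc(OCc2ccccc2)c(OCc2ccccc2)c(OC)c1Br)C(=O)OC/C=C/c1cc(OC)c(OC)c(OC)c1 | intermediate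
12 | (E)-3-(3,4,5-trimethoxyphenyl)allyl 3-[4,5-bis(benzyloxy)-2-bromo-3-methoxyphenyl]-2-diazopropanoate (key-step precursor) | COc1c(Br)c(CC(=[N+]=[N-])C(=O)OC/C=C/c2cc(OC)c(OC)c(OC)c2)cc(OCc2ccccc2)c1OCc1ccccc1 | intermediate
13 | (1S,5R,6S)-1-[4,5-bis(benzyloxy)-2-bromo-3-methoxybenzyl]-6-(3,4,5-trimethoxyphenyl)-3-oxabicyclo[3.1.0]hexan-2-one (aryl exo, trans to C9; formed and consumed in the flask) | O=C1OC[C@@H]2[C@@H](c3cc(OC)c(OC)c(OC)c3)[C@]12Cc1cc(OCc2ccccc2)c(OCc2ccccc2)c(OC)c1Br | intermediate
14 | (3aR,4S,9aS)-5,6-bis(benzyloxy)-8-bromo-7-methoxy-4-(3,4,5-trimethoxyphenyl)-3a,4,9,9a-tetrahydronaphtho[2,3-c]furan-1(3H)-one (tetralin numbering 1S,2R,3S; cis-fused lactone, carbonyl on C3, aryl trans to C9, bromine on C5) | COc1c(Br)c2c(c(OCc3ccccc3)c1OCc1ccccc1)[C@H](c1cc(OC)c(OC)c(OC)c1)[C@H]1COC(=O)[C@H]1C2 | intermediate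
15 | [(1S,2R,3S)-7,8-bis(benzyloxy)-5-bromo-6-methoxy-1-(3,4,5-trimethoxyphenyl)-1,2,3,4-tetrahydronaphthalene-2,3-diyl]dimethanol | COc1c(Br)c2c(c(OCc3ccccc3)c1OCc1ccccc1)[C@H](c1cc(OC)c(OC)c(OC)c1)[C@@H](CO)[C@@H](CO)C2 | intermediate
16 | (6S,7R,8S)-6,7-bis(hydroxymethyl)-3-methoxy-8-(3,4,5-trimethoxyphenyl)-5,6,7,8-tetrahydronaphthalene-1,2-diol | COc1cc2c(c(O)c1O)[C@H](c1cc(OC)c(OC)c(OC)c1)[C@@H](CO)[C@@H](CO)C2 | target

Total step count: 12 (five for the ring A bromide, two for the acetoacetate, five after their union). Longest linear sequence: 10 steps (steps 1–5 and 8–12).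

Steps most likely to fail

**Step 10.**
- What may go wrong:
  - Migration of a C4 hydrogen to the carbene carbon may outrun addition to the alkene.
  - The alpha substituent may erode facial selectivity.
  - The cyclopropane, activated by one carbonyl only, may resist ionisation.
- The fallback sets out from 5 and 10 and returns at 14. It carries C4 through the same two events as a ketone, which removes the migrating hydrogens and gives the cyclopropane a second acceptor.
- Alcohol 5 is oxidised with MnO2 in CH2Cl2 to 4,5-bis(benzyloxy)-2-bromo-3-methoxybenzaldehyde F1.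
- Acetoacetate 10 undergoes ordinary diazo transfer (p-ABSA, Et3N, MeCN) to (E)-3-(3,4,5-trimethoxyphenyl)allyl 2-diazo-3-oxobutanoate F2.
- LiOH in aqueous THF deacetylates this to (E)-3-(3,4,5-trimethoxyphenyl)allyl diazoacetate F3.
- DBU-catalysed aldol-type addition of F3 to F1 gives the racemic 2-diazo-3-hydroxypropanoate F4.
- 2-Iodoxybenzoic acid in DMSO oxidises it to the 2-diazo-3-oxopropanoate F5.
- A chiral cobalt porphyrin of the class proven for acceptor-substituted allylic diazoacetates, [Co(por*)] (por* = D2-symmetric chiral amidoporphyrin, divalent cobalt), closes F5 to the 1-aroyl cyclopropane lactone F6.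
- Sc(OSO2CF3)3 in ClCH2CH2Cl opens the doubly activated ring with Friedel–Crafts capture, the established cyclisation of aryl 2-arylcyclopropyl ketones to 4-aryl-1-tetralones. This gives the 4-oxo tetralin lactone F7.
- Ionic hydrogenation of the aryl ketone (Et3SiH, CF3CO2H) then leads to 14.

**Step 2.**
- What may go wrong: bromine may enter para to the phenol or twice, which would undo the regiochemical logic of ring A.
- The fallback sets out from 2 and returns at 3. It replaces electrophilic substitution by directed metalation.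
- Boc2O with catalytic DMAP converts 2 into methyl 3,4-bis(benzyloxy)-5-[(tert-butoxycarbonyl)oxy]benzoate F8.
- (2,2,6,6-Tetramethylpiperidin-1-yl)MgCl·LiCl in THF at −20 to 0 °C magnesiates the C–H flanked by the two cooperating directing groups (ester and carbonate).
- BrCl2C–CCl2Br then delivers methyl 4,5-bis(benzyloxy)-2-bromo-3-[(tert-butoxycarbonyl)oxy]benzoate F9.
- CF3CO2H in CH2Cl2 removes the carbonate to give 3.

**Step 9.**
- What may go wrong: the acetyl transfer that completes the diazo transfer may stall at the hindered quaternary stage, or prolonged contact with base may degrade the diazo ester.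
- The fallback sets out from 8 and 6 and returns at 12. It makes the diazo group by nitrosation of a primary amine.
- Alcohol 8 is acylated with bromoacetyl bromide and pyridine to (E)-3-(3,4,5-trimethoxyphenyl)allyl bromoacetate F10.
- Benzophenone imine with i-Pr2NEt in MeCN converts it into (E)-3-(3,4,5-trimethoxyphenyl)allyl N-(diphenylmethylene)glycinate F11.
- Alkylation with bromide 6 (Cs2CO3, MeCN) gives the racemic alkylated imine F12.
- Aqueous citric acid in THF liberates the racemic alpha-amino ester F13.
- Isoamyl nitrite with catalytic acetic acid in warm CHCl3 turns the amine into 12.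

Further compounds
F1 | step 10 | 4,5-bis(benzyloxy)-2-bromo-3-methoxybenzaldehyde | COc1c(Br)c(C=O)cc(OCc2ccccc2)c1OCc1ccccc1
F2 | step 10 | (E)-3-(3,4,5-trimethoxyphenyl)allyl 2-diazo-3-oxobutanoate | CC(=O)C(=[N+]=[N-])C(=O)OC/C=C/c1cc(OC)c(OC)c(OC)c1
F3 | step 10 | (E)-3-(3,4,5-trimethoxyphenyl)allyl diazoacetate | [N-]=[N+]=CC(=O)OC/C=C/c1cc(OC)c(OC)c(OC)c1
F4 | step 10 | (E)-3-(3,4,5-trimethoxyphenyl)allyl 3-[4,5-bis(benzyloxy)-2-bromo-3-methoxyphenyl]-2-diazo-3-hydroxypropanoate (racemic) | COc1c(Br)c(C(O)C(=[N+]=[N-])C(=O)OC/C=C/c2cc(OC)c(OC)c(OC)c2)cc(OCc2ccccc2)c1OCc1ccccc1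
F5 | step 10 | (E)-3-(3,4,5-trimethoxyphenyl)allyl 3-[4,5-bis(benzyloxy)-2-bromo-3-methoxyphenyl]-2-diazo-3-oxopropanoate | COc1c(Br)c(C(=O)C(=[N+]=[N-])C(=O)OC/C=C/c2cc(OC)c(OC)c(OC)c2)cc(OCc2ccccc2)c1OCc1ccccc1
F6 | step 10 | (1S,5R,6S)-1-[4,5-bis(benzyloxy)-2-bromo-3-methoxybenzoyl]-6-(3,4,5-trimethoxyphenyl)-3-oxabicyclo[3.1.0]hexan-2-one | O=C1OC[C@@H]2[C@@H](c3cc(OC)c(OC)c(OC)c3)[C@]12C(=O)c1cc(OCc2ccccc2)c(OCc2ccccc2)c(OC)c1Br
F7 | step 10 | (3aR,4S,9aR)-5,6-bis(benzyloxy)-8-bromo-7-methoxy-4-(3,4,5-trimethoxyphenyl)-3a,4-dihydronaphtho[2,3-c]furan-1,9(3H,9aH)-dione | COc1c(Br)c2c(c(OCc3ccccc3)c1OCc1ccccc1)[C@H](c1cc(OC)c(OC)c(OC)c1)[C@H]1COC(=O)[C@H]1C2=O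
F8 | step 2 | methyl 3,4-bis(benzyloxy)-5-[(tert-butoxycarbonyl)oxy]benzoate | COC(=O)c1cc(OC(=O)OC(C)(C)C)c(OCc2ccccc2)c(OCc2ccccc2)c1
F9 | step 2 | methyl 4,5-bis(benzyloxy)-2-bromo-3-[(tert-butoxycarbonyl)oxy]benzoate | COC(=O)c1cc(OCc2ccccc2)c(OCc2ccccc2)c(OC(=O)OC(C)(C)C)c1Br
F10 | step 9 | (E)-3-(3,4,5-trimethoxyphenyl)allyl bromoacetate | BrCC(=O)OC/C=C/c1cc(OC)c(OC)c(OC)c1
F11 | step 9 | (E)-3-(3,4,5-trimethoxyphenyl)allyl N-(diphenylmethylene)glycinate | O=C(CN=C(c1ccccc1)c1ccccc1)OC/C=C/c1cc(OC)c(OC)c(OC)c1
F12 | step 9 | (E)-3-(3,4,5-trimethoxyphenyl)allyl 3-[4,5-bis(benzyloxy)-2-bromo-3-methoxyphenyl]-2-[(diphenylmethylene)amino]propanoate (racemic) | O=C(OC/C=C/c1cc(OC)c(OC)c(OC)c1)C(Cc1cc(OCc2ccccc2)c(OCc2ccccc2)c(OC)c1Br)N=C(c1ccccc1)c1ccccc1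
F13 | step 9 | (E)-3-(3,4,5-trimethoxyphenyl)allyl 2-amino-3-[4,5-bis(benzyloxy)-2-bromo-3-methoxyphenyl]propanoate (racemic) | NC(Cc1cc(OCc2ccccc2)c(OCc2ccccc2)c(OC)c1Br)C(=O)OC/C=C/c1cc(OC)c(OC)c(OC)c1
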